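The target is the meso (6S,6′R) C40 diketone whose two end rings (ring A, ring B) are mirror images. Each ring is cut at the C1–C6 bond, which links the gem-dimethyl carbon C1 to the only stereocentre C6 next to the C4=C5 alkene. A chiral Brønsted acid closes that bond in an open-chain (E)-geranyl sulfone, delivering ring, quaternary carbon and C6 configuration in one operation; the two acid antipodes give the two rings. The precursor carries a 1-phenyltetrazol-5-yl sulfone at C7 so that the cyclised sulfones can be joined directly, one after the other, to a C20 polyene dialdehyde by Julia–Kocienski olefination after C3 oxygenation.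

Key step: step 3

Remark on numbering: carotenoid numbering is used (C1 gem-dimethyl carbon, C3 carbonyl carbon, C4=C5 ring alkene, C6 stereocentre, C7 first chain carbon; primed numbers for ring B).
Remark on the acid: its sense of induction cannot be predicted; the (S,S)-acid is assumed to give the (S)-sulfone, and the two antipodes are exchanged if a first trial shows the reverse.
Remark on the linker: the all-E C20 dialdehyde (crocetindialdehyde) is assumed to be bought as a catalogue compound.
Remark on C3: the carbinol centres at C3 and C3′ are temporary, so both epimers are carried forward until the last step removes them.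

Step 1
Reactants: 1 geranyl bromide; 2 1-phenyl-1H-tetrazole-5-thiol
Product: 3 geranyl 1-phenyl-1H-tetrazol-5-yl sulfide
Conditions: K2CO3, acetone, 0 °C → rt
Reagents that add atoms: none
Why: Thiolate S-alkylation (SN2) at the primary allylic bromide should occur without allylic transposition and with retention of the E alkene, sulfur being the soft nucleophilic site of the tetrazolethiolate.

Step 2
Reactants: 3 geranyl 1-phenyl-1H-tetrazol-5-yl sulfide
Product: 5 geranyl 1-phenyl-1H-tetrazol-5-yl sulfone, via geranyl tetrazolyl sulfoxide 4 (not isolated)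
Conditions: H2O2 (30% aq.), (NH4)6Mo7O24·4H2O (10 mol%), EtOH, 0 °C
Reagents that add atoms: hydrogen peroxide, OO
Why: Molybdate-catalysed peroxide oxidation of a sulfide to the sulfone is chemoselective for sulfur over trisubstituted alkenes, and the cold medium should let sulfoxide 4 be oxidised on before a [2,3]-sigmatropic sulfoxide–sulfenate shift can erode the E geometry.

Step 3
Reactants: 5 geranyl 1-phenyl-1H-tetrazol-5-yl sulfone
Product: 6 (S)-α-cyclogeranyl 1-phenyl-1H-tetrazol-5-yl sulfone, 5-({[(1S)-2,6,6-trimethylcyclohex-2-en-1-yl]methyl}sulfonyl)-1-phenyl-1H-tetrazole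
Conditions: (S,S)-N,N′-bis(triflyl) imidodiphosphorimidate acid from two 3,3′-bis[3,5-bis(trifluoromethyl)phenyl]-(S)-BINOL units (5 mol%), (CF3)3COH–CH2Cl2 (1:4), −40 °C
Reagents that add atoms: none
Why: Proposed new method: The confined chiral acid should protonate C2 of the terminal alkene in Markovnikov fashion, C6 of the C5=C6 alkene then attacks the tertiary C1 cation inside the chiral ion pair, and the conjugate base of the acid removes a C4 proton from the resulting C5 cation, which regenerates the catalyst and leaves the C4=C5 alkene. The closest known reaction types are the racemic Brønsted-acid cyclisation of geranyl aryl sulfones to cyclogeranyl sulfones and the catalytic enantioselective proton-initiated polyene cyclisations with confined imidodiphosphorimidate acids or with chiral 2,2′-binaphthol monoethers activated by SnCl4, which have so far been terminated by an arene or a heteroatom and not by proton loss from a monocyclic sulfone. The one ring closes in a 6-endo-trig mode with respect to the C5=C6 alkene through a chair-like transition state fixed by the E geometry. The new C6 stereocentre is set under catalyst control, because the chiral anion decides which face of C6 meets C1, and the mirror-image acid therefore gives the antipode. The step needs site-selective protonation, face selection and regioselective proton loss: the allylic sulfonyl group lowers the basicity of C5=C6 so that the proton goes to the remote alkene, its oxygens offer the acid a hydrogen-bond anchor next to C6, and the C6–H bond is shielded by the gem-dimethyl and sulfonylmethyl groups, which disfavours the tetrasubstituted isomer at low temperature. The tetrazolyl sulfone is too weakly basic to neutralise the catalyst and is inert to acid.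

Step 4
Reactants: 6 (S)-α-cyclogeranyl 1-phenyl-1H-tetrazol-5-yl sulfone
Product: 7 (S)-3-oxo-α-cyclogeranyl 1-phenyl-1H-tetrazol-5-yl sulfone, 5-({[(1S)-2,6,6-trimethyl-4-oxocyclohex-2-en-1-yl]methyl}sulfonyl)-1-phenyl-1H-tetrazole
Conditions: dirhodium tetracaprolactamate Rh2(cap)4 (1 mol%), t-BuOOH (70% aq.), ClCH2CH2Cl, 40 °C
Reagents that add atoms: tert-butyl hydroperoxide, CC(C)(C)OO
Why: Radical allylic C–H oxidation: the tert-butylperoxyl radical should abstract the accessible secondary C3–H rather than the tertiary C6–H, which is flanked by the gem-dimethyl carbon and deactivated by the sulfonylmethyl group, and oxygenation at C3 gives the conjugated enone, while the base-free medium avoids γ-deprotonation at C6 and loss of sulfinate.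

Step 5
Reactants: 7 (S)-3-oxo-α-cyclogeranyl 1-phenyl-1H-tetrazol-5-yl sulfone
Product: 8 (S)-3-hydroxy-α-cyclogeranyl 1-phenyl-1H-tetrazol-5-yl sulfone, 5-({[(1S)-4-hydroxy-2,6,6-trimethylcyclohex-2-en-1-yl]methyl}sulfonyl)-1-phenyl-1H-tetrazole, both carbinol epimers
Conditions: NaBH4, CeCl3·7H2O, MeOH, −78 °C
Reagents that add atoms: none
Why: Luche 1,2-reduction of the enone is fast at low temperature, leaves the tetrazolyl sulfone and C6 untouched, and creates the C3 carbinol centre under weak substrate control as an epimer mixture, which is accepted because step 14 removes that centre.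

Step 6
Reactants: 8 (S)-3-hydroxy-α-cyclogeranyl 1-phenyl-1H-tetrazol-5-yl sulfone
Product: 9 (S)-3-(tert-butyldimethylsilyloxy)-α-cyclogeranyl 1-phenyl-1H-tetrazol-5-yl sulfone, both C3 epimers
Conditions: TBSCl, imidazole, DMF, rt
Reagents that add atoms: tert-butyldimethylsilyl chloride, CC(C)(C)[Si](C)(C)Cl
Why: Imidazole-promoted silylation of the secondary allylic alcohol masks the hydroxyl group against the strong base of the olefination and is removable by fluoride.

Step 7
Reactants: 5 geranyl 1-phenyl-1H-tetrazol-5-yl sulfone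
Product: 10 (R)-α-cyclogeranyl 1-phenyl-1H-tetrazol-5-yl sulfone, 5-({[(1R)-2,6,6-trimethylcyclohex-2-en-1-yl]methyl}sulfonyl)-1-phenyl-1H-tetrazole
Conditions: (R,R)-N,N′-bis(triflyl) imidodiphosphorimidate acid from two 3,3′-bis[3,5-bis(trifluoromethyl)phenyl]-(R)-BINOL units (5 mol%), (CF3)3COH–CH2Cl2 (1:4), −40 °C
Reagents that add atoms: none
Why: Proposed new method: mirror image of step 3, in which the (R,R)-acid should protonate C2, guide C6 onto the C1 cation from the opposite face within the ion pair in a 6-endo-trig chair closure and remove a C4 proton, so that C6 is set R under catalyst control, the closest known reaction types being the racemic acid cyclisation of geranyl aryl sulfones and enantioselective proton-initiated polyene cyclisation with confined chiral acids.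

Step 8
Reactants: 10 (R)-α-cyclogeranyl 1-phenyl-1H-tetrazol-5-yl sulfone
Product: 11 (R)-3-oxo-α-cyclogeranyl 1-phenyl-1H-tetrazol-5-yl sulfone, 5-({[(1R)-2,6,6-trimethyl-4-oxocyclohex-2-en-1-yl]methyl}sulfonyl)-1-phenyl-1H-tetrazole
Conditions: dirhodium tetracaprolactamate Rh2(cap)4 (1 mol%), t-BuOOH (70% aq.), ClCH2CH2Cl, 40 °C
Reagents that add atoms: tert-butyl hydroperoxide, CC(C)(C)OO
Why: Radical allylic C–H oxidation at the accessible secondary C3 position gives the conjugated enone as in step 4, and the base-free medium leaves C6 untouched.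

Step 9
Reactants: 11 (R)-3-oxo-α-cyclogeranyl 1-phenyl-1H-tetrazol-5-yl sulfone
Product: 12 (R)-3-hydroxy-α-cyclogeranyl 1-phenyl-1H-tetrazol-5-yl sulfone, 5-({[(1R)-4-hydroxy-2,6,6-trimethylcyclohex-2-en-1-yl]methyl}sulfonyl)-1-phenyl-1H-tetrazole, both carbinol epimers
Conditions: NaBH4, CeCl3·7H2O, MeOH, −78 °C
Reagents that add atoms: none
Why: Luche 1,2-reduction of the enone spares the sulfone and C6 and gives the temporary C3 carbinol centre as an epimer mixture that step 14 removes.

Step 10
Reactants: 12 (R)-3-hydroxy-α-cyclogeranyl 1-phenyl-1H-tetrazol-5-yl sulfone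
Product: 13 (R)-3-(tert-butyldimethylsilyloxy)-α-cyclogeranyl 1-phenyl-1H-tetrazol-5-yl sulfone, both C3 epimers
Conditions: TBSCl, imidazole, DMF, rt
Reagents that add atoms: tert-butyldimethylsilyl chloride, CC(C)(C)[Si](C)(C)Cl
Why: Imidazole-promoted silylation of the secondary allylic alcohol protects the hydroxyl group for the olefination.

Step 11
Reactants: 9 (S)-3-(tert-butyldimethylsilyloxy)-α-cyclogeranyl 1-phenyl-1H-tetrazol-5-yl sulfone; 14 crocetindialdehyde, (2E,4E,6E,8E,10E,12E,14E)-2,6,11,15-tetramethylhexadeca-2,4,6,8,10,12,14-heptaenedial (3 equiv)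
Product: 17 (6S)-3-(tert-butyldimethylsilyloxy)-8′-apo-ε-caroten-8′-al, via potassium sulfonyl carbanion 15 (not isolated), via potassium alkoxide adduct 16 (not isolated)
Conditions: KN(SiMe3)2, THF, −78 °C; then cannulated into 14 (3 equiv), THF, −60 °C → rt
Reagents that add atoms: none
Why: Julia–Kocienski olefination: carbanion 15 adds to one formyl group of the excess dialdehyde and adduct 16 collapses by Smiles rearrangement and loss of SO2 and the tetrazolone anion to the C7=C8 alkene, expected mainly E with a conjugated aldehyde, while the C6–H is not acidic here and C6 keeps its configuration.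

Step 12
Reactants: 13 (R)-3-(tert-butyldimethylsilyloxy)-α-cyclogeranyl 1-phenyl-1H-tetrazol-5-yl sulfone; 17 (6S)-3-(tert-butyldimethylsilyloxy)-8′-apo-ε-caroten-8′-al
Product: 20 (6S,6′R)-3,3′-bis(tert-butyldimethylsilyloxy)-ε,ε-carotene, via potassium sulfonyl carbanion 18 (not isolated), via potassium alkoxide adduct 19 (not isolated)
Conditions: KN(SiMe3)2, THF, −78 °C; 17, −78 °C → rt; then I2 (1 mol%), heptane, rt, daylight
Reagents that add atoms: none
Why: Second Julia–Kocienski olefination at the remaining formyl group forms C7′=C8′ by the same addition, Smiles rearrangement and elimination, and the closing iodine-catalysed stereomutation should convert any hindered 7Z or 7′Z isomer into the all-E polyene without affecting C6 or C6′.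

Step 13
Reactants: 20 (6S,6′R)-3,3′-bis(tert-butyldimethylsilyloxy)-ε,ε-carotene
Product: 21 (6S,6′R)-ε,ε-carotene-3,3′-diol, C3 and C3′ epimer mixture
Conditions: Bu4NF, AcOH, THF, rt, dark
Reagents that add atoms: none
Why: Fluoride-induced desilylation buffered by acetic acid should free both allylic carbinols without the ionisation that stronger acid would cause at these positions.

Step 14
Reactants: 21 (6S,6′R)-ε,ε-carotene-3,3′-diol
Product: 22 (6S,6′R)-ε,ε-carotene-3,3′-dione (CNP0344063.2)
Conditions: MnO2 (activated, excess), CH2Cl2, rt, dark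
Reagents that add atoms: none
Why: MnO2 oxidises allylic alcohols selectively under neutral heterogeneous conditions, so both C3 and C3′ carbinol epimers should converge on the dienone while the base-labile C6 and C6′ centres next to the new enones are not epimerised.

Compound list
1 | geranyl bromide, (2E)-1-bromo-3,7-dimethylocta-2,6-diene | CC(C)=CCC/C(C)=C/CBr | starting material
2 | 1-phenyl-1H-tetrazole-5-thiol | SC1=NN=NN1c1ccccc1 | starting material
3 | geranyl 1-phenyl-1H-tetrazol-5-yl sulfide, 5-{[(2E)-3,7-dimethylocta-2,6-dien-1-yl]sulfanyl}-1-phenyl-1H-tetrazole | CC(C)=CCC/C(C)=C/CSC1=NN=NN1c1ccccc1 | intermediate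
4 | geranyl 1-phenyl-1H-tetrazol-5-yl sulfoxide, racemic at sulfur, not isolated | CC(C)=CCC/C(C)=C/CS(=O)C1=NN=NN1c1ccccc1 | intermediate
5 | geranyl 1-phenyl-1H-tetrazol-5-yl sulfone, 5-{[(2E)-3,7-dimethylocta-2,6-dien-1-yl]sulfonyl}-1-phenyl-1H-tetrazole | CC(C)=CCC/C(C)=C/CS(=O)(=O)C1=NN=NN1c1ccccc1 | intermediate
6 | (S)-α-cyclogeranyl 1-phenyl-1H-tetrazol-5-yl sulfone, 5-({[(1S)-2,6,6-trimethylcyclohex-2-en-1-yl]methyl}sulfonyl)-1-phenyl-1H-tetrazole | CC1=CCCC(C)(C)[C@@H]1CS(=O)(=O)C1=NN=NN1c1ccccc1 | intermediate
7 | 5-({[(1S)-2,6,6-trimethyl-4-oxocyclohex-2-en-1-yl]methyl}sulfonyl)-1-phenyl-1H-tetrazole | CC1=CC(=O)CC(C)(C)[C@@H]1CS(=O)(=O)C1=NN=NN1c1ccccc1 | intermediate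
8 | 5-({[(1S)-4-hydroxy-2,6,6-trimethylcyclohex-2-en-1-yl]methyl}sulfonyl)-1-phenyl-1H-tetrazole, both carbinol epimers | CC1=CC(O)CC(C)(C)[C@@H]1CS(=O)(=O)C1=NN=NN1c1ccccc1 | intermediate
9 | 5-({[(1S)-4-{[tert-butyl(dimethyl)silyl]oxy}-2,6,6-trimethylcyclohex-2-en-1-yl]methyl}sulfonyl)-1-phenyl-1H-tetrazole, both silyloxy epimers | CC1=CC(O[Si](C)(C)C(C)(C)C)CC(C)(C)[C@@H]1CS(=O)(=O)C1=NN=NN1c1ccccc1 | intermediate
10 | (R)-α-cyclogeranyl 1-phenyl-1H-tetrazol-5-yl sulfone, 5-({[(1R)-2,6,6-trimethylcyclohex-2-en-1-yl]methyl}sulfonyl)-1-phenyl-1H-tetrazole | CC1=CCCC(C)(C)[C@H]1CS(=O)(=O)C1=NN=NN1c1ccccc1 | intermediate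
11 | 5-({[(1R)-2,6,6-trimethyl-4-oxocyclohex-2-en-1-yl]methyl}sulfonyl)-1-phenyl-1H-tetrazole | CC1=CC(=O)CC(C)(C)[C@H]1CS(=O)(=O)C1=NN=NN1c1ccccc1 | intermediate
12 | 5-({[(1R)-4-hydroxy-2,6,6-trimethylcyclohex-2-en-1-yl]methyl}sulfonyl)-1-phenyl-1H-tetrazole, both carbinol epimers | CC1=CC(O)CC(C)(C)[C@H]1CS(=O)(=O)C1=NN=NN1c1ccccc1 | intermediate
13 | 5-({[(1R)-4-{[tert-butyl(dimethyl)silyl]oxy}-2,6,6-trimethylcyclohex-2-en-1-yl]methyl}sulfonyl)-1-phenyl-1H-tetrazole, both silyloxy epimers | CC1=CC(O[Si](C)(C)C(C)(C)C)CC(C)(C)[C@H]1CS(=O)(=O)C1=NN=NN1c1ccccc1 | intermediate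
14 | crocetindialdehyde, (2E,4E,6E,8E,10E,12E,14E)-2,6,11,15-tetramethylhexadeca-2,4,6,8,10,12,14-heptaenedial | O=C/C(C)=C/C=C/C(C)=C/C=C/C=C(C)/C=C/C=C(C)/C=O | starting material
15 | potassium salt of the C7 carbanion of 9, not isolated | CC1=CC(O[Si](C)(C)C(C)(C)C)CC(C)(C)[C@@H]1[CH-]S(=O)(=O)C1=NN=NN1c1ccccc1.[K+] | intermediate
16 | potassium alkoxide of the β-hydroxy sulfone from 15 and one formyl group of 14, C7/C8 diastereomer mixture, not isolated | CC1=CC(O[Si](C)(C)C(C)(C)C)CC(C)(C)[C@@H]1C(S(=O)(=O)C1=NN=NN1c1ccccc1)C([O-])/C(C)=C/C=C/C(C)=C/C=C/C=C(C)/C=C/C=C(C)/C=O.[K+] | intermediate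
17 | (6S)-3-(tert-butyldimethylsilyloxy)-8′-apo-ε-caroten-8′-al, (2E,4E,6E,8E,10E,12E,14E,16E)-17-[(1S)-4-{[tert-butyl(dimethyl)silyl]oxy}-2,6,6-trimethylcyclohex-2-en-1-yl]-2,6,11,15-tetramethylheptadeca-2,4,6,8,10,12,14,16-octaenal | CC1=CC(O[Si](C)(C)C(C)(C)C)CC(C)(C)[C@@H]1/C=C/C(C)=C/C=C/C(C)=C/C=C/C=C(C)/C=C/C=C(C)/C=O | intermediate
18 | potassium salt of the C7′ carbanion of 13, not isolated | CC1=CC(O[Si](C)(C)C(C)(C)C)CC(C)(C)[C@H]1[CH-]S(=O)(=O)C1=NN=NN1c1ccccc1.[K+] | intermediate
19 | potassium alkoxide of the β-hydroxy sulfone from 18 and 17, C7′/C8′ diastereomer mixture, not isolated | CC1=CC(O[Si](C)(C)C(C)(C)C)CC(C)(C)[C@@H]1/C=C/C(C)=C/C=C/C(C)=C/C=C/C=C(C)/C=C/C=C(C)/C([O-])C(S(=O)(=O)C1=NN=NN1c1ccccc1)[C@H]1C(C)=CC(O[Si](C)(C)C(C)(C)C)CC1(C)C.[K+] | intermediate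
20 | (6S,6′R)-3,3′-bis(tert-butyldimethylsilyloxy)-ε,ε-carotene, all-E | CC1=CC(O[Si](C)(C)C(C)(C)C)CC(C)(C)[C@@H]1/C=C/C(C)=C/C=C/C(C)=C/C=C/C=C(C)/C=C/C=C(C)/C=C/[C@H]1C(C)=CC(O[Si](C)(C)C(C)(C)C)CC1(C)C | intermediate
21 | (6S,6′R)-ε,ε-carotene-3,3′-diol, all-E, C3 and C3′ epimer mixture | CC1=CC(O)CC(C)(C)[C@@H]1/C=C/C(C)=C/C=C/C(C)=C/C=C/C=C(C)/C=C/C=C(C)/C=C/[C@H]1C(C)=CC(O)CC1(C)C | intermediate
22 | (6S,6′R)-ε,ε-carotene-3,3′-dione, all-E, meso | CC1=CC(=O)CC(C)(C)[C@@H]1/C=C/C(C)=C/C=C/C(C)=C/C=C/C=C(C)/C=C/C=C(C)/C=C/[C@H]1C(C)=CC(=O)CC1(C)C | target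

Total step count: 14 steps. Longest linear sequence: 10 steps (steps 1, 2, 3, 4, 5, 6, 11, 12, 13, 14).

Steps most likely to fail

Step 3 (bears the label). The ion pair may discriminate the two faces of C6 poorly, the proton may be lost from C6 or from the C5 methyl group instead of C4, or ring closure may stall because the sulfonyl group lowers the nucleophilicity of the C5=C6 alkene. The fallback replaces asymmetric induction by racemic synthesis and physical separation, which wastes nothing because both antipodes are needed. It sets out from 5: H2SO4 in AcOH at 0–10 °C, the known acid cyclisation of geranyl aryl sulfones, should give racemic α-cyclogeranyl 1-phenyl-1H-tetrazol-5-yl sulfone F1. Preparative chromatography on a polysaccharide chiral stationary phase then separates the antipodes, and the route is rejoined at 6 (the other fraction is 10).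

Step 7 (bears the label). The same loss of face or proton-loss selectivity can occur in the mirror-image series, and supply of the second acid antipode may fall short. The fallback is an independent classical-resolution entry that sets out from thiol 2. Racemic α-cyclogeranic acid F2, taken from the known acid cyclisation of geranic acid, is resolved by fractional crystallisation of its salt with one antipode of 1-phenylethylamine and acidification to give (R)-α-cyclogeranic acid F3. LiAlH4 in Et2O reduces it to (R)-α-cyclogeraniol F4. Mitsunobu coupling with 2 (PPh3, diisopropyl azodicarboxylate, THF) gives (R)-α-cyclogeranyl 1-phenyl-1H-tetrazol-5-yl sulfide F5. Oxidation under the conditions of step 2 rejoins the route at 10.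

Step 11. The carbanion may react at both formyl groups of the dialdehyde, the hindered carbanion may deprotonate the polyenal at a γ-methyl group instead of adding, or E selectivity at C7=C8 may be incomplete. The fallback desymmetrises the linker with a protecting group instead of relying on an excess, and sets out from 14. Neopentyl glycol with pyridinium p-toluenesulfonate in CH2Cl2, stopped at partial conversion, gives crocetindialdehyde mono(neopentyl glycol acetal) F6; unreacted 14 and the bis-acetal are recycled. Carbanion 15, made from 9 as in step 11, olefinates the single free formyl group to give (6S)-3-(tert-butyldimethylsilyloxy)-8′-apo-ε-caroten-8′-al neopentyl glycol acetal F7. Pyridinium p-toluenesulfonate in acetone–water then frees the aldehyde, and the route is rejoined at 17.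

Further compounds
F1 | step 3 | racemic α-cyclogeranyl 1-phenyl-1H-tetrazol-5-yl sulfone | CC1=CCCC(C)(C)C1CS(=O)(=O)C1=NN=NN1c1ccccc1
F2 | step 7 | racemic α-cyclogeranic acid, 2,6,6-trimethylcyclohex-2-ene-1-carboxylic acid | CC1=CCCC(C)(C)C1C(=O)O
F3 | step 7 | (R)-α-cyclogeranic acid, (1R)-2,6,6-trimethylcyclohex-2-ene-1-carboxylic acid | CC1=CCCC(C)(C)[C@H]1C(=O)O
F4 | step 7 | (R)-α-cyclogeraniol, [(1R)-2,6,6-trimethylcyclohex-2-en-1-yl]methanol | CC1=CCCC(C)(C)[C@H]1CO
F5 | step 7 | (R)-α-cyclogeranyl 1-phenyl-1H-tetrazol-5-yl sulfide | CC1=CCCC(C)(C)[C@H]1CSC1=NN=NN1c1ccccc1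
F6 | step 11 | crocetindialdehyde mono(neopentyl glycol acetal), (2E,4E,6E,8E,10E,12E,14E)-15-(5,5-dimethyl-1,3-dioxan-2-yl)-2,6,11-trimethylhexadeca-2,4,6,8,10,12,14-heptaenal | O=C/C(C)=C/C=C/C(C)=C/C=C/C=C(C)/C=C/C=C(C)/C1OCC(C)(C)CO1
F7 | step 11 | (6S)-3-(tert-butyldimethylsilyloxy)-8′-apo-ε-caroten-8′-al neopentyl glycol acetal | CC1=CC(O[Si](C)(C)C(C)(C)C)CC(C)(C)[C@@H]1/C=C/C(C)=C/C=C/C(C)=C/C=C/C=C(C)/C=C/C=C(C)/C1OCC(C)(C)CO1
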